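**Plan**

- Retrosynthesis: cut the CH2–CH2 bond of the bibenzyl bridge first, then the two ring–prenyl bonds at C3 and C5 of the benzoic ring (C1 = carboxyl-bearing carbon, C2 OMe, C4 OH, C6 bridge carbon), then the O-2 methyl bond and the ester and silyl helpers. This leads back to orsellinic acid and 4-(silyloxy)benzyl alcohol.
- Forward: no ring is built. Orsellinic acid is esterified as a fluoride-labile 2-(trimethylsilyl)ethyl ester, benzylated at O-4 and methylated at O-2, debenzylated, prenylated twice ortho to the freed 4-OH, silylated, and joined to the para-siloxybenzyl bromide. One fluoride treatment then removes all three silicon helpers.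
- Enabling feature: the carboxyl carbon on C1 lies ortho to the C6 methyl and acidifies only that CH3 (lateral lithiation to an o-quinodimethane-type dienolate). The para oxygen of the second ring makes its benzylic carbon a strongly activated electrophile. The two bridge carbons are therefore joined in their natural polarity on the fully substituted, diprenylated ring, leaving only deprotection.
- Stereochemistry: the target has no stereocentre and no stereogenic double bond (each alkene carries two methyl groups), so it is one achiral compound and no step has to set configuration.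

Key step: step 7

**Route**

Step 1
Reactants: 1 orsellinic acid (2,4-dihydroxy-6-methylbenzoic acid)
Product: 2 2-(trimethylsilyl)ethyl 2,4-dihydroxy-6-methylbenzoate
Conditions: 2-(trimethylsilyl)ethanol (1.05 equiv), PPh3, DIAD, THF, 0 °C → rt
Reagents that add atoms: 2-(trimethylsilyl)ethanol, C[Si](C)(C)CCO
Why: Mitsunobu esterification activates the alcohol and not the di-ortho-substituted acid, and the carboxylic acid, far more acidic than either phenol, is the pronucleophile, so the ester should form without phenol protection; this ester is chosen because fluoride removes it at the end without hydrolysis at a hindered carbonyl.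

Step 2
Reactants: 2 2-(trimethylsilyl)ethyl 2,4-dihydroxy-6-methylbenzoate
Product: 4 2-(trimethylsilyl)ethyl 4-(benzyloxy)-2-methoxy-6-methylbenzoate, via 4-O-benzyl ether 3 (not isolated)
Conditions: BnBr (1.05 equiv), K2CO3, DMF, rt; then MeI (3 equiv), 45 °C
Reagents that add atoms: benzyl bromide, BrCc1ccccc1; iodomethane, CI
Why: Two Williamson etherifications in sequence: the 4-OH is the more acidic phenol and is not hydrogen-bonded, so it should be benzylated first at room temperature, after which the chelated 2-OH is methylated by excess iodomethane on warming.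

Step 3
Reactants: 4 2-(trimethylsilyl)ethyl 4-(benzyloxy)-2-methoxy-6-methylbenzoate
Product: 5 2-(trimethylsilyl)ethyl 4-hydroxy-2-methoxy-6-methylbenzoate
Conditions: H2 (1 atm), Pd/C, EtOAc, rt
Reagents that add atoms: none
Why: Catalytic hydrogenolysis of the benzyl aryl ether should free only the 4-OH; it is placed before the prenyl alkenes are introduced, and the silyl ester is inert to it.

Step 4
Reactants: 5 2-(trimethylsilyl)ethyl 4-hydroxy-2-methoxy-6-methylbenzoate
Product: 8 2-(trimethylsilyl)ethyl 4-hydroxy-2-methoxy-6-methyl-3,5-bis(3-methylbut-2-en-1-yl)benzoate, via 3-prenyl phenol 6 (not isolated), via 5-prenyl phenol 7 (not isolated)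
Conditions: NaH (2.5 equiv), toluene, 0 °C → rt; prenyl bromide (2.5 equiv, two portions), rt → 50 °C
Reagents that add atoms: prenyl bromide (1-bromo-3-methylbut-2-ene), CC(C)=CCBr
Why: ortho-Selective C-alkylation of a sodium phenoxide in a non-polar solvent (tight ion pair shields oxygen): C3 and C5 are the only free ring positions, both ortho to O-4 and activated by the OMe, and the para position is blocked by C1, so both mono-prenyl isomers should converge on 8.

Step 5
Reactants: 8 2-(trimethylsilyl)ethyl 4-hydroxy-2-methoxy-6-methyl-3,5-bis(3-methylbut-2-en-1-yl)benzoate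
Product: 9 2-(trimethylsilyl)ethyl 4-[(tert-butyldimethylsilyl)oxy]-2-methoxy-6-methyl-3,5-bis(3-methylbut-2-en-1-yl)benzoate
Conditions: TBSCl (1.5 equiv), imidazole (3 equiv), DMF, rt → 40 °C
Reagents that add atoms: tert-butyldimethylsilyl chloride, CC(C)(C)[Si](C)(C)Cl
Why: Imidazole-promoted silylation of the phenol removes the only acidic O–H before the strong-base step and puts on a group that the final fluoride treatment takes off together with the ester.

Step 6
Reactants: 10 {4-[(tert-butyldimethylsilyl)oxy]phenyl}methanol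
Product: 11 [4-(bromomethyl)phenoxy](tert-butyl)dimethylsilane
Conditions: CBr4, PPh3, CH2Cl2, 0 °C; short silica plug (hexanes), used at once
Reagents that add atoms: carbon tetrabromide, BrC(Br)(Br)Br
Why: Appel bromination converts the benzylic alcohol to the bromide under neutral conditions that leave the aryl silyl ether intact.

Step 7
Reactants: 9 2-(trimethylsilyl)ethyl 4-[(tert-butyldimethylsilyl)oxy]-2-methoxy-6-methyl-3,5-bis(3-methylbut-2-en-1-yl)benzoate; 11 [4-(bromomethyl)phenoxy](tert-butyl)dimethylsilane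
Product: 13 2-(trimethylsilyl)ethyl 4-[(tert-butyldimethylsilyl)oxy]-6-(2-{4-[(tert-butyldimethylsilyl)oxy]phenyl}ethyl)-2-methoxy-3,5-bis(3-methylbut-2-en-1-yl)benzoate, via lithiated toluate 12 (not isolated)
Conditions: LDA (commercial solution, 1.15 equiv), THF, −78 °C, 45 min; then 11 (1.3 equiv) in THF, −78 → −40 °C; sat. aq. NH4Cl
Reagents that add atoms: none
Why: Lateral (benzylic) lithiation–alkylation of an ortho-toluate: LDA, complexed to the ester carbonyl on C1, removes a proton from the ortho C6 methyl to give the lithium dienolate 12 (charge delocalised from the exocyclic carbon through C6–C1 into the ester, an o-quinodimethane-type anion), which attacks the benzylic carbon of 11 in an SN2 displacement that restores the aromatic ring and forms the CH2–CH2 bridge. The closest known reaction type is the benzylation of lithiated orsellinate-type 2-alkoxy-6-methylbenzoates with benzyl bromides, applied here to a hexasubstituted ring. No ring is closed and no stereocentre is formed. The step needs site selectivity for the C6 methyl over the two benzylic-allylic prenyl methylenes: only the C6 methyl is ortho to the ester (conjugative stabilisation plus directed deprotonation), whereas the C3 and C5 methylenes are meta to it and should not be removed by LDA at −78 °C. Self-condensation of 12 on the ester of 9 is disfavoured by the two ortho substituents of that ester and the low temperature, the para-siloxy group makes the bromide of 11 a fast electrophile, and the silyl ethers remove every acidic O–H.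

Step 8
Reactants: 13 2-(trimethylsilyl)ethyl 4-[(tert-butyldimethylsilyl)oxy]-6-(2-{4-[(tert-butyldimethylsilyl)oxy]phenyl}ethyl)-2-methoxy-3,5-bis(3-methylbut-2-en-1-yl)benzoate
Product: 14 4-hydroxy-6-[2-(4-hydroxyphenyl)ethyl]-2-methoxy-3,5-bis(3-methylbut-2-en-1-yl)benzoic acid (target)
Conditions: TBAF (5 equiv, 1 M in THF), THF, 0 °C → rt; then cold 0.5 M HCl to pH 4, EtOAc extraction
Reagents that add atoms: none
Why: Fluoride-mediated global desilylation: fluoride attacks all three silicon atoms, the two aryl silyl ethers give phenoxides and the 2-(trimethylsilyl)ethyl ester fragments by β-elimination to the carboxylate, so the acid should be released without hydrolysis at the hindered carbonyl and without acid or hydrogenation conditions that would touch the prenyl groups.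

**Compound list**

1 | orsellinic acid (2,4-dihydroxy-6-methylbenzoic acid) | Cc1cc(O)cc(O)c1C(=O)O | starting material
2 | 2-(trimethylsilyl)ethyl 2,4-dihydroxy-6-methylbenzoate | Cc1cc(O)cc(O)c1C(=O)OCC[Si](C)(C)C | intermediate
3 | 2-(trimethylsilyl)ethyl 4-(benzyloxy)-2-hydroxy-6-methylbenzoate | Cc1cc(OCc2ccccc2)cc(O)c1C(=O)OCC[Si](C)(C)C | intermediate
4 | 2-(trimethylsilyl)ethyl 4-(benzyloxy)-2-methoxy-6-methylbenzoate | COc1cc(OCc2ccccc2)cc(C)c1C(=O)OCC[Si](C)(C)C | intermediate
5 | 2-(trimethylsilyl)ethyl 4-hydroxy-2-methoxy-6-methylbenzoate | COc1cc(O)cc(C)c1C(=O)OCC[Si](C)(C)C | intermediate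
6 | 2-(trimethylsilyl)ethyl 4-hydroxy-2-methoxy-6-methyl-3-(3-methylbut-2-en-1-yl)benzoate | COc1c(CC=C(C)C)c(O)cc(C)c1C(=O)OCC[Si](C)(C)C | intermediate
7 | 2-(trimethylsilyl)ethyl 4-hydroxy-2-methoxy-6-methyl-5-(3-methylbut-2-en-1-yl)benzoate | COc1cc(O)c(CC=C(C)C)c(C)c1C(=O)OCC[Si](C)(C)C | intermediate
8 | 2-(trimethylsilyl)ethyl 4-hydroxy-2-methoxy-6-methyl-3,5-bis(3-methylbut-2-en-1-yl)benzoate | COc1c(CC=C(C)C)c(O)c(CC=C(C)C)c(C)c1C(=O)OCC[Si](C)(C)C | intermediate
9 | 2-(trimethylsilyl)ethyl 4-[(tert-butyldimethylsilyl)oxy]-2-methoxy-6-methyl-3,5-bis(3-methylbut-2-en-1-yl)benzoate | COc1c(CC=C(C)C)c(O[Si](C)(C)C(C)(C)C)c(CC=C(C)C)c(C)c1C(=O)OCC[Si](C)(C)C | intermediate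
10 | {4-[(tert-butyldimethylsilyl)oxy]phenyl}methanol | CC(C)(C)[Si](C)(C)Oc1ccc(CO)cc1 | starting material
11 | [4-(bromomethyl)phenoxy](tert-butyl)dimethylsilane | CC(C)(C)[Si](C)(C)Oc1ccc(CBr)cc1 | intermediate
12 | 2-(trimethylsilyl)ethyl 4-[(tert-butyldimethylsilyl)oxy]-6-(lithiomethyl)-2-methoxy-3,5-bis(3-methylbut-2-en-1-yl)benzoate (lithium dienolate drawn as the C–Li form) | [Li]Cc1c(CC=C(C)C)c(O[Si](C)(C)C(C)(C)C)c(CC=C(C)C)c(OC)c1C(=O)OCC[Si](C)(C)C | intermediate
13 | 2-(trimethylsilyl)ethyl 4-[(tert-butyldimethylsilyl)oxy]-6-(2-{4-[(tert-butyldimethylsilyl)oxy]phenyl}ethyl)-2-methoxy-3,5-bis(3-methylbut-2-en-1-yl)benzoate | COc1c(CC=C(C)C)c(O[Si](C)(C)C(C)(C)C)c(CC=C(C)C)c(CCc2ccc(O[Si](C)(C)C(C)(C)C)cc2)c1C(=O)OCC[Si](C)(C)C | intermediate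
14 | 4-hydroxy-6-[2-(4-hydroxyphenyl)ethyl]-2-methoxy-3,5-bis(3-methylbut-2-en-1-yl)benzoic acid | COc1c(CC=C(C)C)c(O)c(CC=C(C)C)c(CCc2ccc(O)cc2)c1C(=O)O | target

**Step count and risks**

Total step count: 8. Longest linear sequence: 7 steps (steps 1–5, 7 and 8); step 6 is a one-step side branch.

Steps most likely to fail:

1. Step 4 (double C-prenylation). O-Alkylation of the phenoxide, an incomplete second alkylation at the crowded position, or dearomatising over-alkylation may erode the C,C-dialkylation. The fallback replaces phenoxide C-alkylation by two cycles of O-(1,1-dimethylallyl)ation and aromatic Claisen rearrangement. It sets out from 5: Pd(0)-catalysed Tsuji–Trost O-alkylation with tert-butyl 2-methylbut-3-en-2-yl carbonate (Pd(PPh3)4, THF) would give 2-(trimethylsilyl)ethyl 2-methoxy-6-methyl-4-[(2-methylbut-3-en-2-yl)oxy]benzoate F1. Heating (toluene, 110 °C) should bring about the [3,3] rearrangement to the mono-prenyl phenols 6 and 7, either of which serves. A second O-alkylation of this mixture would give 2-(trimethylsilyl)ethyl 2-methoxy-6-methyl-3-(3-methylbut-2-en-1-yl)-4-[(2-methylbut-3-en-2-yl)oxy]benzoate F2 (from 6) and 2-(trimethylsilyl)ethyl 2-methoxy-6-methyl-5-(3-methylbut-2-en-1-yl)-4-[(2-methylbut-3-en-2-yl)oxy]benzoate F3 (from 7). A second Claisen rearrangement, now possible only into the one free ortho position, comes back to the route at 8.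

2. Step 7 (key coupling). Competing deprotonation at a prenyl methylene, Claisen-type self-condensation of the anion, or ionisation and oligomerisation of the bromide may divert the union on the crowded ring. The fallback forms the bridge first and adds the prenyl groups afterwards. It sets out from 4: LDA (THF, −78 °C) would give 2-(trimethylsilyl)ethyl 4-(benzyloxy)-6-(lithiomethyl)-2-methoxybenzoate F4, which 11 should alkylate to 2-(trimethylsilyl)ethyl 4-(benzyloxy)-6-(2-{4-[(tert-butyldimethylsilyl)oxy]phenyl}ethyl)-2-methoxybenzoate F5. Hydrogenolysis (H2, Pd/C, EtOAc) would give 2-(trimethylsilyl)ethyl 6-(2-{4-[(tert-butyldimethylsilyl)oxy]phenyl}ethyl)-4-hydroxy-2-methoxybenzoate F6. Phenoxide o,o'-diprenylation as in step 4 (NaH, toluene, prenyl bromide) would pass through the 3-prenyl phenol 2-(trimethylsilyl)ethyl 6-(2-{4-[(tert-butyldimethylsilyl)oxy]phenyl}ethyl)-4-hydroxy-2-methoxy-3-(3-methylbut-2-en-1-yl)benzoate F7 and the 5-prenyl phenol 2-(trimethylsilyl)ethyl 6-(2-{4-[(tert-butyldimethylsilyl)oxy]phenyl}ethyl)-4-hydroxy-2-methoxy-5-(3-methylbut-2-en-1-yl)benzoate F8 to 2-(trimethylsilyl)ethyl 6-(2-{4-[(tert-butyldimethylsilyl)oxy]phenyl}ethyl)-4-hydroxy-2-methoxy-3,5-bis(3-methylbut-2-en-1-yl)benzoate F9. TBAF (THF) then comes back to the route at 14.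

3. Step 2 (one-pot O-4 benzylation and O-2 methylation). Loss of site selectivity between the two phenols (benzylation at O-2, methylation of unreacted O-4) may give mixtures, and the step also rests on the chemoselectivity of the Mitsunobu esterification before it. The fallback uses a temporary ring that masks the acid and O-2 together. It sets out from 1: acetone, TFAA and TFA (0 °C → rt) would give the acetonide 7-hydroxy-2,2,5-trimethyl-4H-1,3-benzodioxin-4-one F10, whose only free phenol corresponds to O-4. Benzylation (BnBr, K2CO3, acetone) would give 7-(benzyloxy)-2,2,5-trimethyl-4H-1,3-benzodioxin-4-one F11. Opening of the dioxinone with sodium 2-(trimethylsilyl)ethoxide (NaH, 2-(trimethylsilyl)ethanol, THF, 0 °C → rt) should deliver the ester and the free 2-OH in one operation. This comes back to the route at 3, which is then isolated and methylated (MeI, K2CO3, DMF) to 4.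

**Further compounds**

F1 | step 4 | 2-(trimethylsilyl)ethyl 2-methoxy-6-methyl-4-[(2-methylbut-3-en-2-yl)oxy]benzoate | COc1cc(OC(C)(C)C=C)cc(C)c1C(=O)OCC[Si](C)(C)C
F2 | step 4 | 2-(trimethylsilyl)ethyl 2-methoxy-6-methyl-3-(3-methylbut-2-en-1-yl)-4-[(2-methylbut-3-en-2-yl)oxy]benzoate | COc1c(CC=C(C)C)c(OC(C)(C)C=C)cc(C)c1C(=O)OCC[Si](C)(C)C
F3 | step 4 | 2-(trimethylsilyl)ethyl 2-methoxy-6-methyl-5-(3-methylbut-2-en-1-yl)-4-[(2-methylbut-3-en-2-yl)oxy]benzoate | COc1cc(OC(C)(C)C=C)c(CC=C(C)C)c(C)c1C(=O)OCC[Si](C)(C)C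
F4 | step 7 | 2-(trimethylsilyl)ethyl 4-(benzyloxy)-6-(lithiomethyl)-2-methoxybenzoate | [Li]Cc1cc(OCc2ccccc2)cc(OC)c1C(=O)OCC[Si](C)(C)C
F5 | step 7 | 2-(trimethylsilyl)ethyl 4-(benzyloxy)-6-(2-{4-[(tert-butyldimethylsilyl)oxy]phenyl}ethyl)-2-methoxybenzoate | COc1cc(OCc2ccccc2)cc(CCc2ccc(O[Si](C)(C)C(C)(C)C)cc2)c1C(=O)OCC[Si](C)(C)C
F6 | step 7 | 2-(trimethylsilyl)ethyl 6-(2-{4-[(tert-butyldimethylsilyl)oxy]phenyl}ethyl)-4-hydroxy-2-methoxybenzoate | COc1cc(O)cc(CCc2ccc(O[Si](C)(C)C(C)(C)C)cc2)c1C(=O)OCC[Si](C)(C)C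
F7 | step 7 | 2-(trimethylsilyl)ethyl 6-(2-{4-[(tert-butyldimethylsilyl)oxy]phenyl}ethyl)-4-hydroxy-2-methoxy-3-(3-methylbut-2-en-1-yl)benzoate | COc1c(CC=C(C)C)c(O)cc(CCc2ccc(O[Si](C)(C)C(C)(C)C)cc2)c1C(=O)OCC[Si](C)(C)C
F8 | step 7 | 2-(trimethylsilyl)ethyl 6-(2-{4-[(tert-butyldimethylsilyl)oxy]phenyl}ethyl)-4-hydroxy-2-methoxy-5-(3-methylbut-2-en-1-yl)benzoate | COc1cc(O)c(CC=C(C)C)c(CCc2ccc(O[Si](C)(C)C(C)(C)C)cc2)c1C(=O)OCC[Si](C)(C)C
F9 | step 7 | 2-(trimethylsilyl)ethyl 6-(2-{4-[(tert-butyldimethylsilyl)oxy]phenyl}ethyl)-4-hydroxy-2-methoxy-3,5-bis(3-methylbut-2-en-1-yl)benzoate | COc1c(CC=C(C)C)c(O)c(CC=C(C)C)c(CCc2ccc(O[Si](C)(C)C(C)(C)C)cc2)c1C(=O)OCC[Si](C)(C)C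
F10 | step 2 | 7-hydroxy-2,2,5-trimethyl-4H-1,3-benzodioxin-4-one | Cc1cc(O)cc2OC(C)(C)OC(=O)c12
F11 | step 2 | 7-(benzyloxy)-2,2,5-trimethyl-4H-1,3-benzodioxin-4-one | Cc1cc(OCc3ccccc3)cc2OC(C)(C)OC(=O)c12
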